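The bench chemist's habit with a reactive intermediate is to hold it at a steady state, and we try that habit on three flasks of one recipe, where the activated form either closes to the ring or meets a further starting material and gives the open dimer.

in all of them: starting material 0.20 M; activator 1.20 equiv; capture agent 4.00 mM; time 15 s
- autumn: temperature 60 °C
- dawn: temperature 40 °C
- summer: at 40 °C until 5.0 s, from then on at 60 °C

    starting material + activator → activated form (k1 = 4.9 M⁻¹ s⁻¹, Ea1 = 57.0 kJ mol⁻¹)
    activated form → ring (k2 = 1.1 s⁻¹, Ea2 = 67.0 kJ mol⁻¹)
    starting material + activated form → open dimer (k3 = 11 M⁻¹ s⁻¹, Ea3 = 46.0 kJ mol⁻¹)
    starting material + ring → side product (k4 = 0.025 M⁻¹ s⁻¹, Ea4 = 74.0 kJ mol⁻¹)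
    crystals ⇌ ring, rate k5*(cs5 - [ring]) while solid is left; crystals form when [ring] > cs5 (cs5 = 22 mM, k5 = 3.2 s⁻¹)
    capture agent + activated form → trapped intermediate (k6 = 0.88 M⁻¹ s⁻¹, Ea6 = 64.0 kJ mol⁻¹)
    (constants at 40 °C)

- a species is counted by the starting material in it: one open dimer or side product counts as two
- amounts and yields of ring count crystals too
- given per volume of solution although it is solid: crystals
- constants are those at 40 °C; use the activation energies for any other temperature

1. which flask leads in amount of ring, in percent of the starting material charged ("all alike" within 1.5 percentage points) (autumn / dawn / summer / all alike)
2. how much ring is there at the end, in percent of the starting material charged: autumn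
3. how much ring is there at the end, in percent of the starting material charged: dawn
4. how much ring is there at the end, in percent of the starting material charged: summer

We count turnovers of the activated form, leaving the side product and the capture agent aside. A turnover that closes spends one starting material and gives one ring, while a turnover that dimerises spends two and gives none. At the steady state dimerisations and closures stand in the ratio of the dimerisation constant times c(starting material) to the closure constant, so each ring costs one starting material plus a loss that shrinks with c(starting material). We name that loss at the charged concentration the dimer number u, the starting material lost to open dimer for each ring closed at the start. Integrating the cost down to an empty flask gives the ring share: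

u at 40 °C = 2 × 11 M⁻¹ s⁻¹ × 0.20 M / 1.1 s⁻¹ = 4.00

u at 60 °C = u × 2.9 / 4.7 = 2.46

ring share = ln(1 + u) / u

The heated value of u is smaller because closure speeds up by 4.7 and dimerisation by 2.9.

The habit needs the activated form to be short-lived beside the starting material, which means the ratio of the starting material's turnover rate to the closure constant, the drain on the activated form that stays when c(starting material) has fallen, must lie well below one. In these flasks that ratio at the start is

4.9 M⁻¹ s⁻¹ × 0.20 M × 1.20 equiv / 1.1 s⁻¹ = 1.07,

and 0.849 at 60 °C, so at the start we stand past the border at both temperatures. The activated form lags behind the starting material and meets less of it than the rule supposes, so we read the ring shares as floors: dawn above 40.2% and autumn above 50.4%.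

Summer stays cold until 5.0 s. Counting the activation step by itself, with the activator that the dawn share leaves at the end, this is 2.44 turnovers of the starting material, which by this rough count leaves about 8.68% of it for the heat. We therefore give summer the cold floor, above 40.2%, and the lead goes to autumn.

The forecast also names autumn, with 54% for autumn, 41.5% for dawn and 41.7% for summer, and it holds that “The 40 °C chemistry is essentially finished by 5 s, so the later heating in summer changes almost nothing”. Its dawn value stands 1.3 percentage points above our floor.

The simulation puts autumn in the lead, with 57.4% for autumn, 48.1% for dawn and 48.2% for summer, so dawn stands 7.9 points above its floor and autumn 7 points above its own. In summer at the change of temperature, the activated form stood at 1.62% beside 2.14% of starting material. The neighbour of summer charged with 0.12 M of starting material has a cold dimer number of 2.40 and so a floor of 51.0%, and that flask ends with 56.7% of ring.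

Its constants were chosen freely; what happens was integrated by code.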